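The route rests on breaking the C4–C5 bond of ring A. The oxygen on C6 of the target is treated as a ring B carbonyl, which makes C5 its α-carbon and C10 its β-carbon: C10 is set by an enantioselective conjugate methylation, and the enol ether left at C5=C6 is alkylated by a tertiary cation at C4. That one operation closes ring A, joins the gem-dimethyl carbon to C5 and, after equilibration, gives the trans ring fusion. Its precursor is a monocyclic silyl enol ether whose C10 carries methyl and a 4-methoxy-4-methylpentyl chain. Ring B is then oxidised around to the 6β-acetoxy-8-en-7-one, with a side chain from (R)-linalool joined at C9.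

Key step: step 4

Remark: locants follow labdane numbering (ring A C1–C5 and C10, ring B C5–C10, gem-dimethyl on C4, C20 methyl on C10, C17 methyl on C8, side chain C11–C16 on C9), β is the face of the C10 methyl and α the opposite face; the side-chain iodide has one carbon fewer than the C1–C6 part of linalool, so linalool C6 is excised in steps 10 and 11.

Step 1
Reactants: 1 5-bromo-2-methylpent-2-ene
Product: 2 5-bromo-2-methoxy-2-methylpentane
Conditions: MeOH (large excess), H2SO4 (cat.), 40 °C
Reagents that add atoms: methanol, CO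
Why: Acid-catalysed Markovnikov hydroalkoxylation, in which the trisubstituted alkene is protonated to the tertiary cation and captured by excess methanol while the primary bromide is inert under these mild conditions.

Step 2
Reactants: 2 5-bromo-2-methoxy-2-methylpentane; 3 3-ethoxycyclohex-2-en-1-one
Product: 6 3-(4-methoxy-4-methylpentyl)cyclohex-2-en-1-one, via alkylmagnesium bromide 4 (not isolated), via bromomagnesium alkoxide 5 (not isolated)
Conditions: Mg, THF, 40 °C; then 3, THF, 0 °C; then 1 M HCl, 0 °C, brief
Reagents that add atoms: water, O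
Why: Grignard 1,2-addition to the vinylogous ester followed by acid hydrolysis with allylic transposition (Stork–Danheiser-type sequence) gives the 3-alkyl enone, and the short exposure to cold dilute acid spares the tertiary methyl ether.

Step 3
Reactants: 6 3-(4-methoxy-4-methylpentyl)cyclohex-2-en-1-one
Product: 8 {[(R)-3-(4-methoxy-4-methylpentyl)-3-methylcyclohex-1-en-1-yl]oxy}trimethylsilane, via dimethylaluminium enolate 7 (not isolated)
Conditions: AlMe3 (1.4 equiv), Cu(OTf)2 (2 mol %), 2,2′-biphenol phosphoramidite of bis[1-(2-naphthyl)ethyl]amine (4 mol %), Et2O, −30 °C; then Me3SiOTf, THF, −30 °C; Et3N, pentane, cold aq NaHCO3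
Reagents that add atoms: trimethylaluminium, C[Al](C)C; trimethylsilyl trifluoromethanesulfonate, C[Si](C)(C)OS(=O)(=O)C(F)(F)F
Why: Copper-catalysed asymmetric conjugate addition of AlMe3 to a 3-alkylcyclohexenone is an established way to β-quaternary ketones, the ligand antipode being chosen so that methyl adds to the enone face that makes C10 R (the target's arrangement), and silylating the aluminium enolate in place with the triflate (aluminium enolates react poorly with chlorosilanes) fixes the double bond at C5=C6, which deprotonation of the free ketone would not do.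

Step 4
Reactants: 8 {[(R)-3-(4-methoxy-4-methylpentyl)-3-methylcyclohex-1-en-1-yl]oxy}trimethylsilane
Product: 10 trans-4,4,10-trimethyldecal-6-one (5α-H; 10β-methyl), via cis-fused C5 epimer 9 (not isolated)
Conditions: TiCl4 (1.1 equiv), 2,6-di-tert-butyl-4-methylpyridine (0.5 equiv), CH2Cl2, −78 °C; aq NaHCO3; then NaOMe, MeOH, 50 °C
Reagents that add atoms: none
Why: TiCl4 binds and ionises the tertiary methyl ether to the C4 carbocation (the hindered pyridine removes adventitious acid so that the enol ether is not protodesilylated), C5 of the enol ether attacks the cation, and chloride strips silicon from the resulting oxocarbenium ion to leave the C6 ketone. The closest known chemistry is the Lewis-acid SN1 α-tert-alkylation of silyl enol ethers by tertiary halides and enol-silane-terminated cation cyclisations, and ionisation of tertiary methyl ethers by TiCl4 is familiar from initiators of cationic polymerisation. Ring A closes in a 6-(enolexo) mode, 6-exo-trig when counted from the C5=C6 bond, through a chair-like array C10–C1–C2–C3–C4–C5. The tether reaches only the enol face on its own side, so C4 should bond axially to ring B and the cis-fused ketone 9 is the expected kinetic product; because C5 is α to the carbonyl, methoxide equilibrates it to trans-fused 10, in which both rings are chairs and C4 is equatorial on ring B, so the new C5 centre is under thermodynamic control by the fixed C10 centre. The step needs C-alkylation at C5 and not at C7 or on oxygen: the regiodefined enol ether from step 3 secures the site, and a six-membered closure of a soft enol carbon onto a tertiary cation favours C–C bond formation.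

Step 5
Reactants: 10 trans-4,4,10-trimethyldecal-6-one
Product: 12 trans-4,4,10-trimethyl-Δ7-octal-6-one, via trimethylsilyl enol ether 11 (not isolated)
Conditions: Me3SiCl, LiN(i-Pr)2, THF, −78 °C (in situ trap); solvent exchange; Pd(OAc)2 (1.1 equiv), MeCN, 25 °C
Reagents that add atoms: none
Why: Saegusa–Ito dehydrogenation, in which kinetic silylation can occur only toward C7 (C5 is a shielded methine) and the palladium enolate loses β-hydride from C8, over-oxidation being excluded because C4 and C10 are quaternary.

Step 6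
Reactants: 12 trans-4,4,10-trimethyl-Δ7-octal-6-one
Product: 13 7α,8α-epoxy-trans-4,4,10-trimethyldecal-6-one
Conditions: 30% H2O2, NaOH (cat.), MeOH, 0 °C
Reagents that add atoms: hydrogen peroxide, OO
Why: Weitz–Scheffer nucleophilic epoxidation, in which hydroperoxide adds to C8 from the α face, anti to the axial C10 methyl, and the enolate closes the oxirane; the new C7 and C8 centres are erased again in steps 7 and 8.

Step 7
Reactants: 13 7α,8α-epoxy-trans-4,4,10-trimethyldecal-6-one
Product: 15 trans-4,4,10-trimethyl-Δ6-octal-8α-ol, via epoxy hydrazone 14 (not isolated)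
Conditions: N2H4·H2O (3 equiv), AcOH (0.2 equiv), MeOH, 0 → 25 °C
Reagents that add atoms: none
Why: Wharton transposition, in which the epoxy hydrazone opens to an allylic alcohol–vinyldiazene that loses N2, moving the oxygen function from C6 to C8 and leaving the C6=C7 double bond.

Step 8
Reactants: 15 trans-4,4,10-trimethyl-Δ6-octal-8α-ol
Product: 16 trans-4,4,10-trimethyl-Δ6-octal-8-one
Conditions: Dess–Martin periodinane, CH2Cl2, 25 °C
Reagents that add atoms: none
Why: Dess–Martin oxidation of a secondary allylic alcohol to the enone under mild, non-epimerising conditions.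

Step 9
Reactants: 17 (R)-linalool
Product: 18 (R)-3,7-dimethyl-3-(triethylsilyloxy)octa-1,6-diene
Conditions: Et3SiOTf, 2,6-lutidine, CH2Cl2, −78 → 0 °C
Reagents that add atoms: triethylsilyl trifluoromethanesulfonate, CC[Si](CC)(CC)OS(=O)(=O)C(F)(F)F
Why: Silylation of the tertiary allylic alcohol with a silyl triflate and a hindered base, which does not touch the stereocentre that becomes C13.

Step 10
Reactants: 18 (R)-3,7-dimethyl-3-(triethylsilyloxy)octa-1,6-diene
Product: 20 (R)-4-methyl-4-(triethylsilyloxy)hex-5-enoic acid, via aldehyde 19 (not isolated)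
Conditions: O3 (1.0 equiv, Sudan red 7B end point), CH2Cl2, −78 °C; PPh3; then NaClO2, NaH2PO4, 2-methylbut-2-ene, t-BuOH/H2O, 25 °C
Reagents that add atoms: ozone, [O-][O+]=O; sodium chlorite, [Na+].[O-]Cl=O
Why: Ozonolysis is selective because the electron-rich trisubstituted alkene reacts far faster than the vinyl group shielded by the adjacent fully substituted carbon, and Pinnick oxidation of the crude aldehyde gives the acid without affecting alkene or silyl ether.

Step 11
Reactants: 20 (R)-4-methyl-4-(triethylsilyloxy)hex-5-enoic acid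
Product: 22 (R)-5-iodo-3-methyl-3-(triethylsilyloxy)pent-1-ene, via thiohydroxamate ester 21 (not isolated)
Conditions: N-hydroxypyridine-2-thione, N,N′-dicyclohexylcarbodiimide, DMAP (cat.), CH2Cl2, 0 °C, dark; then CHI3 (2 equiv), hν (tungsten lamp), 25 °C
Reagents that add atoms: iodoform, IC(I)I
Why: Barton decarboxylative iodination, in which the thiohydroxamate ester fragments in a radical chain to a primary radical that abstracts iodine from CHI3; the radical is of the pent-4-enyl type and does not cyclise or rearrange at a competitive rate, so vinyl group and stereocentre are kept (the acid is used at once to avoid lactonisation).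

Step 12
Reactants: 16 trans-4,4,10-trimethyl-Δ6-octal-8-one; 22 (R)-5-iodo-3-methyl-3-(triethylsilyloxy)pent-1-ene
Product: 24 9α-[(R)-3-methyl-3-(triethylsilyloxy)pent-4-enyl]-trans-4,4,10-trimethyl-Δ6-octal-8-one (9β-H), via lithium dienolate 23 (not isolated)
Conditions: LiN(i-Pr)2 (1.1 equiv), THF, −78 °C; then 22 (1.3 equiv), DMPU, −78 → 0 °C
Reagents that add atoms: none
Why: Kinetic α′-deprotonation of the enone (C9 is its only α-CH2) and SN2 alkylation of the cross-conjugated lithium dienolate by the primary iodide, the electrophile approaching anti to the axial C10 methyl; the C9 configuration is erased in step 13.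

Step 13
Reactants: 24 9α-alkylated enone
Product: 26 C8 enol triflate of 24 (C6=C7 and C8=C9 diene; triflyloxy on C8), via potassium enolate 25 (not isolated)
Conditions: KN(SiMe3)2, THF, −78 → −40 °C; then PhNTf2, −78 → 0 °C
Reagents that add atoms: N-phenylbis(trifluoromethanesulfonimide), O=S(=O)(N(c1ccccc1)S(=O)(=O)C(F)(F)F)C(F)(F)F
Why: The remaining C9–H is the only α-hydrogen, so kinetic deprotonation gives a single tetrasubstituted enolate that is O-sulfonylated (enol triflate formation).

Step 14
Reactants: 26 C8 enol triflate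
Product: 27 (13R)-13-(triethylsilyloxy)labda-6,8,14-triene
Conditions: MeZnCl (2 equiv), PdCl2(dppf) (5 mol %), THF, 50 °C
Reagents that add atoms: methylzinc chloride, C[Zn]Cl
Why: Negishi cross-coupling of an alkenyl triflate with a methylzinc reagent places the C17 methyl on C8 and fixes the C6=C7 and C8=C9 double bonds without regiochemical ambiguity.

Step 15
Reactants: 27 (13R)-13-(triethylsilyloxy)labda-6,8,14-triene
Product: 29 (13R)-9α-hydroxy-13-(triethylsilyloxy)labda-7,14-dien-6-one, via endoperoxide 28 (not isolated)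
Conditions: O2, tetraphenylporphyrin (cat.), visible light, CH2Cl2, −20 °C; then DBU, 0 → 25 °C
Reagents that add atoms: dioxygen, O=O
Why: Singlet oxygen adds [4+2] to the cisoid ring B diene from the α face, as with steroidal 5,7-dienes, and the base-induced Kornblum–DeLaMare rearrangement can remove only the C6–H because C9 carries none, giving the C6 ketone and the 9α tertiary alcohol while the monosubstituted side-chain alkene is inert to singlet oxygen.

Step 16
Reactants: 29 (13R)-9α-hydroxy-13-(triethylsilyloxy)labda-7,14-dien-6-one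
Product: 30 (13R)-13-(triethylsilyloxy)labda-7,14-diene-6β,9α-diol
Conditions: NaBH4, CeCl3·7H2O, MeOH, −40 → 0 °C
Reagents that add atoms: none
Why: Luche 1,2-reduction, in which hydride attacks the C6 carbonyl from the α face because the β face is blocked by the syn-axial C10 and C4β methyl groups, setting the 6β (axial) alcohol with the C6 configuration of the target.

Step 17
Reactants: 30 (13R)-13-(triethylsilyloxy)labda-7,14-diene-6β,9α-diol
Product: 31 (13R)-9α-hydroxy-13-(triethylsilyloxy)labda-7,14-dien-6β-yl acetate
Conditions: Ac2O, DMAP, pyridine, 40 °C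
Reagents that add atoms: acetic anhydride, CC(=O)OC(C)=O
Why: DMAP-catalysed acylation of the secondary allylic alcohol, the tertiary C9 hydroxyl next to the quaternary C10 being too hindered to compete.

Step 18
Reactants: 31 (13R)-9α-hydroxy-13-(triethylsilyloxy)labda-7,14-dien-6β-yl acetate
Product: 32 (13R)-6β-acetoxy-13-(triethylsilyloxy)labda-8,14-dien-7-one
Conditions: pyridinium chlorochromate [C5H5NH][CrO3Cl] (3 equiv), 4 Å molecular sieves, CH2Cl2, 25 °C
Reagents that add atoms: none
Why: Babler–Dauben oxidative 1,3-transposition, in which the chromate ester of the tertiary allylic C9 alcohol shifts to C7 by a [3,3] process and is oxidised there, giving the C7 ketone conjugated with the tetrasubstituted C8=C9 bond without touching C6.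

Step 19
Reactants: 32 (13R)-6β-acetoxy-13-(triethylsilyloxy)labda-8,14-dien-7-one
Product: 33 (13R)-6β-acetoxy-13-hydroxylabda-8,14-dien-7-one (CNP0328351.1)
Conditions: HF·pyridine, pyridine, THF, 0 → 25 °C
Reagents that add atoms: none
Why: Fluoride-mediated cleavage of the tertiary triethylsilyl ether under buffered, non-basic conditions that leave the α-acetoxy enone and its epimerisable C6 centre intact.

Compound list
1 | 5-bromo-2-methylpent-2-ene | CC(C)=CCCBr | starting material
2 | 5-bromo-2-methoxy-2-methylpentane | COC(C)(C)CCCBr | intermediate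
3 | 3-ethoxycyclohex-2-en-1-one | CCOC1=CC(=O)CCC1 | starting material
4 | (4-methoxy-4-methylpentyl)magnesium bromide | COC(C)(C)CCC[Mg]Br | intermediate
5 | bromomagnesium 3-ethoxy-1-(4-methoxy-4-methylpentyl)cyclohex-2-en-1-olate (racemic) | CCOC1=CC(CCCC(C)(C)OC)(O[Mg]Br)CCC1 | intermediate
6 | 3-(4-methoxy-4-methylpentyl)cyclohex-2-en-1-one | COC(C)(C)CCCC1=CC(=O)CCC1 | intermediate
7 | dimethylaluminium (R)-3-(4-methoxy-4-methylpentyl)-3-methylcyclohex-1-en-1-olate | COC(C)(C)CCC[C@]1(C)CCCC(O[Al](C)C)=C1 | intermediate
8 | {[(R)-3-(4-methoxy-4-methylpentyl)-3-methylcyclohex-1-en-1-yl]oxy}trimethylsilane (C10 arranged as in the target; the descriptor differs only through priorities) | COC(C)(C)CCC[C@]1(C)CCCC(O[Si](C)(C)C)=C1 | intermediate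
9 | cis-4,4,10-trimethyldecal-6-one (5β-H, 10β-methyl), (4aR,8aR)-4a,8,8-trimethyloctahydronaphthalen-1(2H)-one | O=C1CCC[C@@]2(C)CCCC(C)(C)[C@@H]12 | intermediate
10 | trans-4,4,10-trimethyldecal-6-one (5α-H, 10β-methyl), (4aR,8aS)-4a,8,8-trimethyloctahydronaphthalen-1(2H)-one | O=C1CCC[C@@]2(C)CCCC(C)(C)[C@H]12 | intermediate
11 | trimethylsilyl enol ether of 10 (C6–O–Si, C6=C7) | C[Si](C)(C)OC1=CCC[C@@]2(C)CCCC(C)(C)[C@H]12 | intermediate
12 | trans-4,4,10-trimethyl-Δ7-octal-6-one (5α-H, 10β-methyl) | O=C1C=CC[C@@]2(C)CCCC(C)(C)[C@H]12 | intermediate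
13 | 7α,8α-epoxy-trans-4,4,10-trimethyldecal-6-one | O=C1[C@H]2O[C@H]2C[C@@]3(C)CCCC(C)(C)[C@H]13 | intermediate
14 | hydrazone of 13 | NN=C1[C@H]2O[C@H]2C[C@@]3(C)CCCC(C)(C)[C@H]13 | intermediate
15 | trans-4,4,10-trimethyl-Δ6-octal-8α-ol | C1=C[C@@H](O)C[C@@]2(C)CCCC(C)(C)[C@H]12 | intermediate
16 | trans-4,4,10-trimethyl-Δ6-octal-8-one | C1=CC(=O)C[C@@]2(C)CCCC(C)(C)[C@H]12 | intermediate
17 | (R)-linalool | C=C[C@](C)(O)CCC=C(C)C | starting material
18 | (R)-3,7-dimethyl-3-(triethylsilyloxy)octa-1,6-diene | C=C[C@](C)(O[Si](CC)(CC)CC)CCC=C(C)C | intermediate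
19 | (R)-4-methyl-4-(triethylsilyloxy)hex-5-enal | C=C[C@](C)(O[Si](CC)(CC)CC)CCC=O | intermediate
20 | (R)-4-methyl-4-(triethylsilyloxy)hex-5-enoic acid | C=C[C@](C)(O[Si](CC)(CC)CC)CCC(=O)O | intermediate
21 | 2-thioxopyridin-1(2H)-yl (R)-4-methyl-4-(triethylsilyloxy)hex-5-enoate | C=C[C@](C)(O[Si](CC)(CC)CC)CCC(=O)ON1C=CC=CC1=S | intermediate
22 | (R)-5-iodo-3-methyl-3-(triethylsilyloxy)pent-1-ene | C=C[C@](C)(O[Si](CC)(CC)CC)CCI | intermediate
23 | lithium dienolate of 16 (O–Li on C8, C8=C9, C6=C7) | C1=CC(O[Li])=C[C@@]2(C)CCCC(C)(C)[C@H]12 | intermediate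
24 | 9α-[(R)-3-methyl-3-(triethylsilyloxy)pent-4-enyl]-trans-4,4,10-trimethyl-Δ6-octal-8-one (9β-H) | C=C[C@](C)(O[Si](CC)(CC)CC)CC[C@@H]1C(=O)C=C[C@H]2C(C)(C)CCC[C@]12C | intermediate
25 | potassium enolate of 24 (O–K on C8, C8=C9) | C=C[C@](C)(O[Si](CC)(CC)CC)CCC1=C(O[K])C=C[C@H]2C(C)(C)CCC[C@]12C | intermediate
26 | C8 enol triflate of 24 (C6=C7, C8=C9) | C=C[C@](C)(O[Si](CC)(CC)CC)CCC1=C(OS(=O)(=O)C(F)(F)F)C=C[C@H]2C(C)(C)CCC[C@]12C | intermediate
27 | (13R)-13-(triethylsilyloxy)labda-6,8,14-triene (5α-H, 10β-methyl) | C=C[C@](C)(O[Si](CC)(CC)CC)CCC1=C(C)C=C[C@H]2C(C)(C)CCC[C@]12C | intermediate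
28 | (13R)-6α,9α-epidioxy-13-(triethylsilyloxy)labda-7,14-diene | C=C[C@](C)(O[Si](CC)(CC)CC)CC[C@@]12OO[C@@H](C=C1C)[C@H]3C(C)(C)CCC[C@]23C | intermediate
29 | (13R)-9α-hydroxy-13-(triethylsilyloxy)labda-7,14-dien-6-one | C=C[C@](C)(O[Si](CC)(CC)CC)CC[C@@]1(O)C(C)=CC(=O)[C@H]2C(C)(C)CCC[C@]12C | intermediate
30 | (13R)-13-(triethylsilyloxy)labda-7,14-diene-6β,9α-diol | C=C[C@](C)(O[Si](CC)(CC)CC)CC[C@@]1(O)C(C)=C[C@@H](O)[C@H]2C(C)(C)CCC[C@]12C | intermediate
31 | (13R)-9α-hydroxy-13-(triethylsilyloxy)labda-7,14-dien-6β-yl acetate | C=C[C@](C)(O[Si](CC)(CC)CC)CC[C@@]1(O)C(C)=C[C@@H](OC(C)=O)[C@H]2C(C)(C)CCC[C@]12C | intermediate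
32 | (13R)-6β-acetoxy-13-(triethylsilyloxy)labda-8,14-dien-7-one | C=C[C@](C)(O[Si](CC)(CC)CC)CCC1=C(C)C(=O)[C@@H](OC(C)=O)[C@H]2C(C)(C)CCC[C@]12C | intermediate
33 | (5S,6S,10S,13R)-6β-acetoxy-13-hydroxylabda-8,14-dien-7-one (CNP0328351.1) | C=C[C@](C)(O)CCC1=C(C)C(=O)[C@@H](OC(C)=O)[C@H]2C(C)(C)CCC[C@]12C | target

Total step count: 19. Longest linear sequence: 16 steps (steps 1–8 and 12–19); the side-chain branch is steps 9–11.

Steps most likely to fail

Step 4. Ionisation of the ether may be outrun by protodesilylation of the enol ether, the cation may lose a proton instead of cyclising, and the ring-fusion equilibrium may not lie far enough on the trans side. The fallback builds ring A by aldol condensation and adds the second C4 methyl afterwards. It sets out from 3: the Grignard reagent from commercial 2-(3-chloropropyl)-2-methyl-1,3-dioxolane, [3-(2-methyl-1,3-dioxolan-2-yl)propyl]magnesium chloride F1, is added to 3 and the adduct is hydrolysed with cold dilute acid, keeping the ketal, to 3-[3-(2-methyl-1,3-dioxolan-2-yl)propyl]cyclohex-2-en-1-one F2. The conjugate methylation of step 3 with aqueous work-up gives (S)-3-methyl-3-[3-(2-methyl-1,3-dioxolan-2-yl)propyl]cyclohexanone F3, and aqueous acid frees (R)-3-methyl-3-(4-oxopentyl)cyclohexanone F4. Intramolecular aldol condensation (KOH, MeOH), in which only attack of C5 on the chain carbonyl can dehydrate to a conjugated enone, gives (4aR)-4a,8-dimethyl-3,4,4a,5,6,7-hexahydronaphthalen-1(2H)-one F5. Conjugate addition of Me2CuLi with Me3SiCl, hydrolysis and methoxide equilibration come back to the route at 10.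

Step 12. C-alkylation at the neopentyl C9 may be too slow, so that proton transfer, O-alkylation or dehydroiodination of the iodide take over. The fallback replaces the ketone enolate by a metalated hydrazone. It sets out from 16: condensation with N,N-dimethylhydrazine gives the N,N-dimethylhydrazone of 16 F6; deprotonation at C9 with LiN(i-Pr)2 and alkylation with 22 gives the N,N-dimethylhydrazone of 24 F7, the aza-enolate being more nucleophilic and less prone to proton exchange. Hydrolysis with aqueous Cu(OAc)2 comes back at 24.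

Step 7. Hydrazone formation at the shielded C6 carbonyl may be slow, so that hydrazine opens or reduces the epoxide before the diazene fragmentation can occur. The fallback moves the carbonyl through a 1,3-dione. It sets out from 13: Pd(PPh3)4 with 1,2-bis(diphenylphosphino)ethane in hot toluene isomerises the epoxy ketone to trans-4,4,10-trimethyldecalin-6,8-dione F8. Acid-catalysed enol etherification (MeOH, HC(OMe)3, TsOH) at the less hindered C8 carbonyl gives 8-methoxy-trans-4,4,10-trimethyl-Δ7-octal-6-one F9. Reduction of the C6 carbonyl with i-Bu2AlH gives 8-methoxy-trans-4,4,10-trimethyl-Δ7-octal-6β-ol F10, and dilute acid hydrolyses the enol ether with loss of the C6 hydroxyl, coming back at 16 (15 is bypassed).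

Further compounds
F1 | step 4 | [3-(2-methyl-1,3-dioxolan-2-yl)propyl]magnesium chloride | CC1(CCC[Mg]Cl)OCCO1
F2 | step 4 | 3-[3-(2-methyl-1,3-dioxolan-2-yl)propyl]cyclohex-2-en-1-one | CC1(CCCC2=CC(=O)CCC2)OCCO1
F3 | step 4 | (S)-3-methyl-3-[3-(2-methyl-1,3-dioxolan-2-yl)propyl]cyclohexanone | CC1(CCC[C@]2(C)CCCC(=O)C2)OCCO1
F4 | step 4 | (R)-3-methyl-3-(4-oxopentyl)cyclohexanone | CC(=O)CCC[C@]1(C)CCCC(=O)C1
F5 | step 4 | (4aR)-4a,8-dimethyl-3,4,4a,5,6,7-hexahydronaphthalen-1(2H)-one | CC1=C2C(=O)CCC[C@@]2(C)CCC1
F6 | step 12 | N,N-dimethylhydrazone of 16 | C1=CC(=NN(C)C)C[C@@]2(C)CCCC(C)(C)[C@H]12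
F7 | step 12 | N,N-dimethylhydrazone of 24 | C=C[C@](C)(O[Si](CC)(CC)CC)CC[C@@H]1C(=NN(C)C)C=C[C@H]2C(C)(C)CCC[C@]12C
F8 | step 7 | trans-4,4,10-trimethyldecalin-6,8-dione | O=C1CC(=O)C[C@@]2(C)CCCC(C)(C)[C@H]12
F9 | step 7 | 8-methoxy-trans-4,4,10-trimethyl-Δ7-octal-6-one | O=C1C=C(OC)C[C@@]2(C)CCCC(C)(C)[C@H]12
F10 | step 7 | 8-methoxy-trans-4,4,10-trimethyl-Δ7-octal-6β-ol | O[C@@H]1C=C(OC)C[C@@]2(C)CCCC(C)(C)[C@H]12
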